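## Retrosynthetic overview

1. Target ⇐ Et3Si removal ⇐ site- and face-selective peracid epoxidation of C1=C10 of a 3-O-silyl germacra-1(10)E,4Z,11(13)-trien-12,6α-olide that already carries the (2S,3S)-epoxyangelate; the 1,10-oxirane is made last.
2. Trienolide ⇐ one operation: ten-membered carbocycle closed at C6–C7 (the farnesyl C1–C10 bond) by intramolecular allylboration of a Z-enal, then 6,12-lactone by acyl transfer. Ring order: carbocycle → γ-lactone → oxirane.
3. Acyclic C15 enal–allylboronate ⇐ syn-hydroalumination/borylmethylation of a γ-acyloxy ynoate; the ester comes from (2S,3S)-2,3-epoxy-2-methylbutanoic acid (Sharpless epoxidation of angelyl alcohol).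
4. C8 carbinol ⇐ Zn/ProPhenol addition of methyl propiolate; C3 carbinol and the 4Z olefin ⇐ Ni/Cr coupling with (Z)-3-iodobut-2-en-1-ol.
5. Core C8–C9–C10(Me)=C1–C2–C3 ⇐ but-3-yn-1-ol by Zr-catalysed methylalumination and oxirane opening.

Assumption: atoms are referred to by germacrane numbering (C1–C15; lactone carbonyl C12, exocyclic methylene C13, methyls C14 and C15); all numbered starting materials and the unnumbered reagents are commercial.

## Route

Step 1
Reactants: 1 but-2-yn-1-ol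
Product: 3 (Z)-3-iodobut-2-en-1-ol, via cyclic sodium vinylalanate 2 (not isolated)
Conditions: NaAlH2(OCH2CH2OMe)2, THF, 0 °C to rt; then I2, −78 °C
Reagents that add atoms: iodine, II
Why: Hydroxyl-directed trans-hydroalumination of the propargylic alcohol puts Al on C3 cis to CH2O in a five-membered alanate, and iodinolysis with retention gives the Z iodide that later becomes the 4Z olefin.

Step 2
Reactants: 4 methyl (Z)-2-methylbut-2-enoate (methyl angelate)
Product: 5 (Z)-2-methylbut-2-en-1-ol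
Conditions: iBu2AlH (2.2 equiv), CH2Cl2, −78 °C
Reagents that add atoms: none
Why: 1,2-Reduction of the enoate with iBu2AlH at low temperature gives the allylic alcohol without Z/E isomerisation.

Step 3
Reactants: 5 (Z)-2-methylbut-2-en-1-ol
Product: 6 [(2R,3S)-2,3-dimethyloxiran-2-yl]methanol
Conditions: Ti(OiPr)4 (10 mol%), D-(−)-diethyl tartrate (12 mol%), t-BuOOH, 4 Å MS, CH2Cl2, −20 °C
Reagents that add atoms: tert-butyl hydroperoxide, CC(C)(C)OO
Why: Sharpless asymmetric epoxidation; the D-(−)-tartrate complex delivers oxygen to the olefin face that gives the (2R,3S) epoxy alcohol (the antipode of the L-(+)-tartrate product), setting both side-chain stereocentres.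

Step 4
Reactants: 6 [(2R,3S)-2,3-dimethyloxiran-2-yl]methanol
Product: 7 (2S,3S)-2,3-dimethyloxirane-2-carboxylic acid
Conditions: RuCl3 (2 mol%), NaIO4, MeCN/EtOAc/H2O, rt
Reagents that add atoms: water, O; sodium periodate, [Na+].[O-]I(=O)(=O)=O
Why: RuO4-mediated oxidation of the primary alcohol to the acid leaves both epoxide stereocentres untouched (the descriptor at C2 changes from R to S only through priority).

Step 5
Reactants: 8 but-3-yn-1-ol
Product: 9 1-[(but-3-yn-1-yloxy)methyl]-4-methoxybenzene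
Conditions: NaH, 4-methoxybenzyl chloride, Bu4NI (cat.), THF, 0 °C to rt
Reagents that add atoms: 4-methoxybenzyl chloride, COc1ccc(CCl)cc1
Why: Williamson etherification of the alkoxide masks the future C8 oxygen with a group that DDQ can later remove beside silyl ethers.

Step 6
Reactants: 9 1-[(but-3-yn-1-yloxy)methyl]-4-methoxybenzene; 10 oxirane
Product: 13 (E)-6-[(4-methoxybenzyl)oxy]-4-methylhex-3-en-1-ol, via alkenyl(dimethyl)alane 11 (not isolated), via lithium alkenyl(butyl)alanate 12 (not isolated)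
Conditions: Me3Al, Cp2ZrCl2 (25 mol%), CH2Cl2, 0 °C to rt; then n-BuLi, hexane/THF, −78 °C; oxirane, −78 to 0 °C
Reagents that add atoms: trimethylaluminium, C[Al](C)C
Why: Negishi Zr-catalysed syn-methylalumination puts the C14 methyl on C10 and Al on C1, and the derived alanate opens oxirane with retention, fixing the 1(10)E olefin and attaching C2–C3.

Step 7
Reactants: 13 (E)-6-[(4-methoxybenzyl)oxy]-4-methylhex-3-en-1-ol
Product: 14 (E)-6-[(4-methoxybenzyl)oxy]-4-methylhex-3-enal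
Conditions: Dess–Martin periodinane, pyridine, CH2Cl2, 0 °C; used crude
Reagents that add atoms: none
Why: Buffered Dess–Martin oxidation gives the β,γ-unsaturated aldehyde without moving the olefin into conjugation.

Step 8
Reactants: 14 (E)-6-[(4-methoxybenzyl)oxy]-4-methylhex-3-enal; 3 (Z)-3-iodobut-2-en-1-ol
Product: 15 (2Z,4S,6E)-9-[(4-methoxybenzyl)oxy]-3,7-dimethylnona-2,6-diene-1,4-diol
Conditions: CrCl2 (4 equiv), NiCl2 (2 mol%), Et3N, N-[2-(4-isopropyl-4,5-dihydrooxazol-2-yl)-6-methylphenyl]methanesulfonamide (enantiomer that gives the 4S alcohol), THF, rt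
Reagents that add atoms: none
Why: Nozaki–Hiyama–Kishi Ni/Cr coupling adds the alkenylchromium chemoselectively to the aldehyde with retention of the Z geometry and tolerates the free hydroxyl, and the chromium-bound chiral oxazoline–sulfonamide selects the aldehyde face to set C3 (S).

Step 9
Reactants: 15 (2Z,4S,6E)-9-[(4-methoxybenzyl)oxy]-3,7-dimethylnona-2,6-diene-1,4-diol
Product: 16 1-methoxy-4-({[(3E,6S,7Z)-3,7-dimethyl-6,9-bis(triethylsilyloxy)nona-3,7-dien-1-yl]oxy}methyl)benzene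
Conditions: Et3SiCl (2.5 equiv), imidazole, DMF, 0 °C to rt
Reagents that add atoms: chlorotriethylsilane, CC[Si](Cl)(CC)CC
Why: Double silylation blocks the C3 hydroxyl (which would otherwise form a lactol and then a furan with the later Z-enal) and leaves the primary C6 silyl ether as a latent aldehyde.

Step 10
Reactants: 16 the bis(triethylsilyl) 4-methoxybenzyl ether
Product: 17 (3E,6S,7Z)-3,7-dimethyl-6,9-bis(triethylsilyloxy)nona-3,7-dien-1-ol
Conditions: DDQ, CH2Cl2/pH 7 buffer, 0 °C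
Reagents that add atoms: none
Why: Oxidative cleavage of the 4-methoxybenzyl ether by DDQ under buffered conditions frees only the C8 hydroxyl and leaves the silyl ethers and olefins intact.

Step 11
Reactants: 17 (3E,6S,7Z)-3,7-dimethyl-6,9-bis(triethylsilyloxy)nona-3,7-dien-1-ol
Product: 18 (3E,6S,7Z)-3,7-dimethyl-6,9-bis(triethylsilyloxy)nona-3,7-dienal
Conditions: Dess–Martin periodinane, pyridine, CH2Cl2, 0 °C; used crude
Reagents that add atoms: none
Why: Buffered Dess–Martin oxidation gives the C8 aldehyde without olefin migration or silyl loss.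

Step 12
Reactants: 18 (3E,6S,7Z)-3,7-dimethyl-6,9-bis(triethylsilyloxy)nona-3,7-dienal; 19 methyl propiolate
Product: 21 methyl (4R,6E,9S,10Z)-4-hydroxy-6,10-dimethyl-9,12-bis(triethylsilyloxy)dodeca-6,10-dien-2-ynoate, via methylzinc acetylide 20 (not isolated)
Conditions: Me2Zn (3 equiv), ProPhenol ligand (20 mol%, antipode that gives the 4R alcohol), Ph3P=O (40 mol%), toluene, 4 °C
Reagents that add atoms: none
Why: Catalytic asymmetric alkynylation (dinuclear zinc–ProPhenol) adds the propiolate acetylide to one aldehyde face under catalyst control, setting C8 (R) and bringing in C7, C11 and C12.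

Step 13
Reactants: 21 the (4R)-hydroxy ynoate; 7 (2S,3S)-2,3-dimethyloxirane-2-carboxylic acid
Product: 22 methyl (4R,6E,9S,10Z)-4-{[(2S,3S)-2,3-dimethyloxirane-2-carbonyl]oxy}-6,10-dimethyl-9,12-bis(triethylsilyloxy)dodeca-6,10-dien-2-ynoate
Conditions: 7, 2,4,6-trichlorobenzoyl chloride, Et3N, THF, rt; then 21, DMAP, toluene, 0 °C to rt
Reagents that add atoms: none
Why: Yamaguchi esterification couples the hindered α-quaternary epoxy acid through its mixed anhydride with retention at C8 (acyl–oxygen bond formation), installing the final side chain before ring closure.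

Step 14
Reactants: 22 the γ-acyloxy ynoate; 23 2-(iodomethyl)-4,4,5,5-tetramethyl-1,3,2-dioxaborolane
Product: 25 methyl (2Z,4R,6E,9S,10Z)-4-{[(2S,3S)-2,3-dimethyloxirane-2-carbonyl]oxy}-6,10-dimethyl-2-[(4,4,5,5-tetramethyl-1,3,2-dioxaborolan-2-yl)methyl]-9,12-bis(triethylsilyloxy)dodeca-2,6,10-trienoate, via α-alumino enoate 24 (not isolated)
Conditions: iBu2AlH (1.3 equiv), HMPA, THF, 0 °C; then 23, 0 °C to rt
Reagents that add atoms: none
Why: Conjugate syn-hydroalumination of the ynoate (iBu2AlH–HMPA) puts H on C7 and Al on C11, and alkylation of this α-metallo enoate with the iodomethylboronate (Matteson-type 1,2-shift) keeps the geometry, so C8 ends cis to the ester and CH2B trans to it, the geometry needed for the anti allylboration.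

Step 15
Reactants: 25 the allylboronate bis(silyl ether)
Product: 26 methyl (2Z,4R,6E,9S,10Z)-4-{[(2S,3S)-2,3-dimethyloxirane-2-carbonyl]oxy}-6,10-dimethyl-12-oxo-2-[(4,4,5,5-tetramethyl-1,3,2-dioxaborolan-2-yl)methyl]-9-(triethylsilyloxy)dodeca-2,6,10-trienoate
Conditions: (COCl)2, DMSO, CH2Cl2, −78 to −30 °C; Et3N, −78 °C; used at once
Reagents that add atoms: none
Why: Swern conditions cleave and oxidise the primary allylic triethylsilyl ether directly to the Z-enal while the secondary silyl ether, the ester-deactivated allylboronate and the Z geometry survive at low temperature.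

Step 16
Reactants: 26 the Z-enal allylboronate
Product: 28 3β-(triethylsilyloxy)-8β-[(2S,3S)-2,3-dimethyloxirane-2-carbonyloxy]germacra-1(10)E,4Z,11(13)-trien-12,6α-olide (3S,6R,7R,8R), via ring-closed pinacol borate 27 (not isolated)
Conditions: Sc(OTf)3 (10 mol%), 4 Å MS, toluene (2 mM), rt to 50 °C
Reagents that add atoms: none
Why: Proposed new method: the boron on C13 delivers C7 to the tethered enal carbon C6 through a chair six-membered Zimmerman–Traxler transition state (closest known reaction: Sc(OTf)3-catalysed intermolecular allylboration of aldehydes with 2-alkoxycarbonyl allylboronates, which gives α-methylene-γ-butyrolactones stereospecifically); with C8 cis to the ester and both ring bonds equatorial the chair gives the 6,7-anti adduct (H-6β, H-7α), the C8 centre is expected to steer the enal to the face anti to the C8–C9 bond with H-8 in the enoate plane (7α-H/8β-O), and the borate oxygen then closes the trans-fused lactone with loss of MeOBpin.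

Step 17
Reactants: 28 the silyl-protected trienolide
Product: 29 1β,10α-epoxy-3β-(triethylsilyloxy)-8β-[(2S,3S)-2,3-dimethyloxirane-2-carbonyloxy]germacra-4Z,11(13)-dien-12,6α-olide (1R,3S,6R,7R,8R,10R)
Conditions: mCPBA (1.1 equiv), CH2Cl2, −20 to 0 °C; aq. NaHCO3/Na2S2O3 work-up
Reagents that add atoms: 3-chloroperoxybenzoic acid, OOC(=O)c1cccc(Cl)c1
Why: Prilezhaev epoxidation picks the electron-rich C1=C10 olefin (C4=C5 is deactivated by two allylic C–O bonds, C11=C13 is conjugated to the lactone) and attacks its exposed outer face in the ground-state conformer with C14 on the β side, so the E olefin gives the trans 1β,10α oxirane (1R,10R).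

Step 18
Reactants: 29 the silyl-protected bis-epoxide
Product: 30 target CNP0268255.2, 1β,10α-epoxy-3β-hydroxy-8β-[(2S,3S)-2,3-dimethyloxirane-2-carbonyloxy]germacra-4Z,11(13)-dien-12,6α-olide
Conditions: HF·pyridine, pyridine/THF, 0 °C
Reagents that add atoms: none
Why: Pyridine-buffered fluoride desilylation frees the 3β-hydroxyl without opening either oxirane, adding to the α-methylene lactone or touching any stereocentre.

## Compound list

1 | but-2-yn-1-ol | CC#CCO | starting material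
2 | sodium 2,2-bis(2-methoxyethoxy)-3-methyl-2,5-dihydro-1,2-oxaaluminol-2-uide (Al on C3, cis to CH2O) | [Na+].CC1=CCO[Al-]1(OCCOC)OCCOC | intermediate (not isolated)
3 | (Z)-3-iodobut-2-en-1-ol | C/C(I)=C/CO | intermediate
4 | methyl (Z)-2-methylbut-2-enoate (methyl angelate) | C/C=C(/C)C(=O)OC | starting material
5 | (Z)-2-methylbut-2-en-1-ol | C/C=C(/C)CO | intermediate
6 | [(2R,3S)-2,3-dimethyloxiran-2-yl]methanol | OC[C@@]1(C)O[C@H]1C | intermediate
7 | (2S,3S)-2,3-dimethyloxirane-2-carboxylic acid | OC(=O)[C@@]1(C)O[C@H]1C | intermediate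
8 | but-3-yn-1-ol | C#CCCO | starting material
9 | 1-[(but-3-yn-1-yloxy)methyl]-4-methoxybenzene | C#CCCOCc1ccc(OC)cc1 | intermediate
10 | oxirane | C1CO1 | starting material
11 | dimethyl[(E)-4-[(4-methoxybenzyl)oxy]-2-methylbut-1-en-1-yl]alane (Al cis to the new methyl) | C[Al](C)/C=C(\C)CCOCc1ccc(OC)cc1 | intermediate (not isolated)
12 | lithium butyl(dimethyl)[(E)-4-[(4-methoxybenzyl)oxy]-2-methylbut-1-en-1-yl]alanate | [Li+].CCCC[Al-](C)(C)/C=C(\C)CCOCc1ccc(OC)cc1 | intermediate (not isolated)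
13 | (E)-6-[(4-methoxybenzyl)oxy]-4-methylhex-3-en-1-ol | OCC/C=C(\C)CCOCc1ccc(OC)cc1 | intermediate
14 | (E)-6-[(4-methoxybenzyl)oxy]-4-methylhex-3-enal | O=CC/C=C(\C)CCOCc1ccc(OC)cc1 | intermediate
15 | (2Z,4S,6E)-9-[(4-methoxybenzyl)oxy]-3,7-dimethylnona-2,6-diene-1,4-diol | OC/C=C(/C)[C@@H](O)C/C=C(\C)CCOCc1ccc(OC)cc1 | intermediate
16 | 1-methoxy-4-({[(3E,6S,7Z)-3,7-dimethyl-6,9-bis(triethylsilyloxy)nona-3,7-dien-1-yl]oxy}methyl)benzene | CC[Si](CC)(CC)OC/C=C(/C)[C@@H](O[Si](CC)(CC)CC)C/C=C(\C)CCOCc1ccc(OC)cc1 | intermediate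
17 | (3E,6S,7Z)-3,7-dimethyl-6,9-bis(triethylsilyloxy)nona-3,7-dien-1-ol | CC[Si](CC)(CC)OC/C=C(/C)[C@@H](O[Si](CC)(CC)CC)C/C=C(\C)CCO | intermediate
18 | (3E,6S,7Z)-3,7-dimethyl-6,9-bis(triethylsilyloxy)nona-3,7-dienal | CC[Si](CC)(CC)OC/C=C(/C)[C@@H](O[Si](CC)(CC)CC)C/C=C(\C)CC=O | intermediate
19 | methyl propiolate | C#CC(=O)OC | starting material
20 | methyl 3-(methylzincio)prop-2-ynoate | C[Zn]C#CC(=O)OC | intermediate (not isolated)
21 | methyl (4R,6E,9S,10Z)-4-hydroxy-6,10-dimethyl-9,12-bis(triethylsilyloxy)dodeca-6,10-dien-2-ynoate | CC[Si](CC)(CC)OC/C=C(/C)[C@@H](O[Si](CC)(CC)CC)C/C=C(\C)C[C@@H](O)C#CC(=O)OC | intermediate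
22 | methyl (4R,6E,9S,10Z)-4-{[(2S,3S)-2,3-dimethyloxirane-2-carbonyl]oxy}-6,10-dimethyl-9,12-bis(triethylsilyloxy)dodeca-6,10-dien-2-ynoate | CC[Si](CC)(CC)OC/C=C(/C)[C@@H](O[Si](CC)(CC)CC)C/C=C(\C)C[C@@H](OC(=O)[C@@]1(C)O[C@H]1C)C#CC(=O)OC | intermediate
23 | 2-(iodomethyl)-4,4,5,5-tetramethyl-1,3,2-dioxaborolane | ICB1OC(C)(C)C(C)(C)O1 | starting material
24 | α-alumino enoate: compound 25 with iBu2Al on C11 in place of CH2Bpin (Al cis to H-7, C8 cis to the ester) | CC[Si](CC)(CC)OC/C=C(/C)[C@@H](O[Si](CC)(CC)CC)C/C=C(\C)C[C@@H](OC(=O)[C@@]1(C)O[C@H]1C)/C=C(\C(=O)OC)[Al](CC(C)C)CC(C)C | intermediate (not isolated)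
25 | methyl (2Z,4R,6E,9S,10Z)-4-{[(2S,3S)-2,3-dimethyloxirane-2-carbonyl]oxy}-6,10-dimethyl-2-[(4,4,5,5-tetramethyl-1,3,2-dioxaborolan-2-yl)methyl]-9,12-bis(triethylsilyloxy)dodeca-2,6,10-trienoate | CC[Si](CC)(CC)OC/C=C(/C)[C@@H](O[Si](CC)(CC)CC)C/C=C(\C)C[C@@H](OC(=O)[C@@]1(C)O[C@H]1C)/C=C(\C(=O)OC)CB2OC(C)(C)C(C)(C)O2 | intermediate
26 | methyl (2Z,4R,6E,9S,10Z)-4-{[(2S,3S)-2,3-dimethyloxirane-2-carbonyl]oxy}-6,10-dimethyl-12-oxo-2-[(4,4,5,5-tetramethyl-1,3,2-dioxaborolan-2-yl)methyl]-9-(triethylsilyloxy)dodeca-2,6,10-trienoate | O=C/C=C(/C)[C@@H](O[Si](CC)(CC)CC)C/C=C(\C)C[C@@H](OC(=O)[C@@]1(C)O[C@H]1C)/C=C(\C(=O)OC)CB2OC(C)(C)C(C)(C)O2 | intermediate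
27 | ring-closed borate: methyl 2-(cyclodeca-3,7-dien-1-yl)acrylate with 6α-OBpin, 7α-H, 3β-OSiEt3, 8β-acyloxy, 1(10)E, 4Z (germacrane numbering) | C=C(C(=O)OC)[C@H]1[C@H](OB2OC(C)(C)C(C)(C)O2)/C=C(/C)[C@@H](O[Si](CC)(CC)CC)C/C=C(\C)C[C@H]1OC(=O)[C@@]3(C)O[C@H]3C | intermediate (not isolated)
28 | 3β-(triethylsilyloxy)-8β-[(2S,3S)-2,3-dimethyloxirane-2-carbonyloxy]germacra-1(10)E,4Z,11(13)-trien-12,6α-olide (3S,6R,7R,8R) | C=C1C(=O)O[C@@H]2/C=C(/C)[C@@H](O[Si](CC)(CC)CC)C/C=C(\C)C[C@@H](OC(=O)[C@@]3(C)O[C@H]3C)[C@@H]12 | intermediate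
29 | 1β,10α-epoxy-3β-(triethylsilyloxy)-8β-[(2S,3S)-2,3-dimethyloxirane-2-carbonyloxy]germacra-4Z,11(13)-dien-12,6α-olide (1R,3S,6R,7R,8R,10R) | C=C1C(=O)O[C@@H]2/C=C(/C)[C@@H](O[Si](CC)(CC)CC)C[C@H]3O[C@]3(C)C[C@@H](OC(=O)[C@@]4(C)O[C@H]4C)[C@@H]12 | intermediate
30 | CNP0268255.2, 1β,10α-epoxy-3β-hydroxy-8β-[(2S,3S)-2,3-dimethyloxirane-2-carbonyloxy]germacra-4Z,11(13)-dien-12,6α-olide | C=C1C(=O)O[C@@H]2/C=C(/C)[C@@H](O)C[C@H]3O[C@]3(C)C[C@@H](OC(=O)[C@@]3(C)O[C@H]3C)[C@@H]12 | target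

## Step count and risks

Total step count: 18 (steps 1–18). Longest linear sequence: 14 steps (steps 5–18, from but-3-yn-1-ol 8). Side branches: step 1 (iodide 3) and steps 2–4 (acid 7).

Steps most likely to fail:

**Step 16 (macrocyclic allylboration/lactonisation).** The ester-deactivated allylboronate may be too slow at 2 mM, Sc(OTf)3 may isomerise the Z-enal, and the facial bias exerted by C8 is the least predictable element of the route. The fallback sets out from 25 and comes back at 28. The C–B bond of 25 is oxidised (NaBO3·4H2O, THF/H2O) to methyl (2Z,4R,6E,9S,10Z)-4-{[(2S,3S)-2,3-dimethyloxirane-2-carbonyl]oxy}-2-(hydroxymethyl)-6,10-dimethyl-9,12-bis(triethylsilyloxy)dodeca-2,6,10-trienoate F1. CBr4/PPh3 turns this into the allylic bromide methyl (2E,4R,6E,9S,10Z)-2-(bromomethyl)-4-{[(2S,3S)-2,3-dimethyloxirane-2-carbonyl]oxy}-6,10-dimethyl-9,12-bis(triethylsilyloxy)dodeca-2,6,10-trienoate F2. The selective Swern oxidation of the primary silyl ether gives the bromo enal methyl (2E,4R,6E,9S,10Z)-2-(bromomethyl)-4-{[(2S,3S)-2,3-dimethyloxirane-2-carbonyl]oxy}-6,10-dimethyl-12-oxo-9-(triethylsilyloxy)dodeca-2,6,10-trienoate F3. F3 is closed with CrCl2 in THF/DMF at 1 mM (Nozaki–Hiyama allylchromium addition, then lactonisation of the chromium alkoxide) to 28. The allylchromium is far more nucleophilic than the boronate, equilibrates its geometry before a chair transition state, and can be chelated by the C8 acyloxy carbonyl, so both reactivity and facial control rest on a different element.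

**Step 14 (hydroalumination/borylmethylation).** iBu2AlH may attack the epoxy ester or the α-alumino enoate may alkylate poorly. The fallback sets out from 22 and comes back at 25. Syn-hydrostannation with Bu3SnH and Pd(PPh3)4 (tin goes α to the ester) gives methyl (2E,4R,6E,9S,10Z)-4-{[(2S,3S)-2,3-dimethyloxirane-2-carbonyl]oxy}-6,10-dimethyl-2-(tributylstannyl)-9,12-bis(triethylsilyloxy)dodeca-2,6,10-trienoate F4. Iododestannylation with I2 gives methyl (2E,4R,6E,9S,10Z)-4-{[(2S,3S)-2,3-dimethyloxirane-2-carbonyl]oxy}-2-iodo-6,10-dimethyl-9,12-bis(triethylsilyloxy)dodeca-2,6,10-trienoate F5. Negishi coupling of F5 with IZnCH2Bpin and Pd(PPh3)4, with retention of the olefin geometry, gives 25. No aluminium hydride is used on this path.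

**Step 12 (asymmetric alkynylation).** The enolisable β,γ-unsaturated aldehyde may give low yield or selectivity. The fallback sets out from 18 and comes back at 21. LiC≡CCO2Me (from 19 and LiN(SiMe3)2, THF, −78 °C) is added to give the C4-epimeric methyl (6E,9S,10Z)-4-hydroxy-6,10-dimethyl-9,12-bis(triethylsilyloxy)dodeca-6,10-dien-2-ynoate F6. Dess–Martin oxidation gives the ynone methyl (6E,9S,10Z)-6,10-dimethyl-4-oxo-9,12-bis(triethylsilyloxy)dodeca-6,10-dien-2-ynoate F7. Noyori transfer hydrogenation with RuCl[(R,R)-TsDPEN](p-cymene) in iPrOH gives 21; the (R,R) complex is chosen by analogy with simple alkynyl ketones.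

Further compounds

F1 | step 16 | methyl (2Z,4R,6E,9S,10Z)-4-{[(2S,3S)-2,3-dimethyloxirane-2-carbonyl]oxy}-2-(hydroxymethyl)-6,10-dimethyl-9,12-bis(triethylsilyloxy)dodeca-2,6,10-trienoate | CC[Si](CC)(CC)OC/C=C(/C)[C@@H](O[Si](CC)(CC)CC)C/C=C(\C)C[C@@H](OC(=O)[C@@]1(C)O[C@H]1C)/C=C(\C(=O)OC)CO
F2 | step 16 | methyl (2E,4R,6E,9S,10Z)-2-(bromomethyl)-4-{[(2S,3S)-2,3-dimethyloxirane-2-carbonyl]oxy}-6,10-dimethyl-9,12-bis(triethylsilyloxy)dodeca-2,6,10-trienoate | CC[Si](CC)(CC)OC/C=C(/C)[C@@H](O[Si](CC)(CC)CC)C/C=C(\C)C[C@@H](OC(=O)[C@@]1(C)O[C@H]1C)/C=C(\C(=O)OC)CBr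
F3 | step 16 | methyl (2E,4R,6E,9S,10Z)-2-(bromomethyl)-4-{[(2S,3S)-2,3-dimethyloxirane-2-carbonyl]oxy}-6,10-dimethyl-12-oxo-9-(triethylsilyloxy)dodeca-2,6,10-trienoate | O=C/C=C(/C)[C@@H](O[Si](CC)(CC)CC)C/C=C(\C)C[C@@H](OC(=O)[C@@]1(C)O[C@H]1C)/C=C(\C(=O)OC)CBr
F4 | step 14 | methyl (2E,4R,6E,9S,10Z)-4-{[(2S,3S)-2,3-dimethyloxirane-2-carbonyl]oxy}-6,10-dimethyl-2-(tributylstannyl)-9,12-bis(triethylsilyloxy)dodeca-2,6,10-trienoate | CC[Si](CC)(CC)OC/C=C(/C)[C@@H](O[Si](CC)(CC)CC)C/C=C(\C)C[C@@H](OC(=O)[C@@]1(C)O[C@H]1C)/C=C(\C(=O)OC)[Sn](CCCC)(CCCC)CCCC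
F5 | step 14 | methyl (2E,4R,6E,9S,10Z)-4-{[(2S,3S)-2,3-dimethyloxirane-2-carbonyl]oxy}-2-iodo-6,10-dimethyl-9,12-bis(triethylsilyloxy)dodeca-2,6,10-trienoate | CC[Si](CC)(CC)OC/C=C(/C)[C@@H](O[Si](CC)(CC)CC)C/C=C(\C)C[C@@H](OC(=O)[C@@]1(C)O[C@H]1C)/C=C(\C(=O)OC)I
F6 | step 12 | methyl (6E,9S,10Z)-4-hydroxy-6,10-dimethyl-9,12-bis(triethylsilyloxy)dodeca-6,10-dien-2-ynoate (both C4 epimers) | CC[Si](CC)(CC)OC/C=C(/C)[C@@H](O[Si](CC)(CC)CC)C/C=C(\C)CC(O)C#CC(=O)OC
F7 | step 12 | methyl (6E,9S,10Z)-6,10-dimethyl-4-oxo-9,12-bis(triethylsilyloxy)dodeca-6,10-dien-2-ynoate | CC[Si](CC)(CC)OC/C=C(/C)[C@@H](O[Si](CC)(CC)CC)C/C=C(\C)CC(=O)C#CC(=O)OC
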